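C9 is the hydroxymethyl carbon and C7' the benzylic CH2. The retrosynthesis first returns C9 to a carboxyl group and C7' to an aldehyde carbon (cutting C7'–guaiacyl). It then cuts C2–C3 and C4–C5 of the oxolane (O1, C2 trimethoxyphenyl, C3, C4, C5) together.
Enabling feature: C2–O1–C5 is the three-atom skeleton of a carbonyl ylide ArCH=O(+)–CH2(−). C3 and C4 carry their arms C9 and C7' cis, so C9–C3–C4–C7' is the C(=O)–CH=CH–CH(OR) chain of a 5-alkoxybutenolide.
Ring order going forward: the lactone ring comes first (furfural to butenolide) and the oxolane ring is annulated onto its alkene by the cycloaddition. The lactone is then dismantled by aryl addition at C7', benzylic C–O hydrogenolysis and reduction of C9.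
Stereochemistry: (+)-menthol plus crystallisation fixes the 5S acetal carbon, which sends the dipole to the opposite alkene face and sets C3 and C4 absolutely. The ring-locked cis alkene gives 3,4-cis, exo approach of the outward ylide gives 2,3-trans, and the controlling acetal carbon ends as the achiral C7'H2.

Key step: step 5

Assumption: the lactol carbon, and later the benzylic lactone carbon (both the future C7'), form as epimer mixtures and are drawn without configuration, because this carbon ends as a CH2 group.

Step 1
Reactants: 1 furfural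
Product: 2 5-hydroxyfuran-2(5H)-one (racemic)
Conditions: O2, methylene blue (cat.), hν (visible), MeOH, 0–20 °C
Reagents that add atoms: dioxygen, O=O
Why: Dye-sensitised singlet-oxygen [4+2] photooxygenation of the furan should give the 2,5-endoperoxide, which methanol fragments at the formyl group (lost as methyl formate) to the pseudoacid, whose lactol carbon is racemic and configurationally labile, as step 2 requires.

Step 2
Reactants: 2 5-hydroxyfuran-2(5H)-one; 3 (+)-menthol, (1S,2R,5S)
Product: 4 (5S)-5-[(1S,2R,5S)-menthyloxy]furan-2(5H)-one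
Conditions: TsOH·H2O (cat.), toluene, reflux, azeotropic water removal; crystallisation from petroleum ether, −20 °C; mother liquor re-equilibrated (cat. TsOH) and crystallised again
Reagents that add atoms: none
Why: Acid-catalysed acetalisation of the pseudoacid gives both C5 epimers, which interconvert through the oxocarbenium ion, and only the (5S)-epimer of the (+)-menthyl series is crystalline, so a crystallisation-induced diastereomer transformation sets and purifies the acetal stereocentre.

Step 3
Reactants: 5 3,4,5-trimethoxybenzaldehyde; 6 (trimethylsilyl)methanol (2.2 equiv)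
Product: 7 3,4,5-trimethoxybenzaldehyde bis[(trimethylsilyl)methyl] acetal
Conditions: TsOH·H2O (cat.), toluene, reflux, azeotropic water removal
Reagents that add atoms: none
Why: This is ordinary acid-catalysed acetalisation of an aromatic aldehyde with a primary alcohol, driven by water removal, in which the silylmethyl C–Si bonds tolerate catalytic sulfonic acid and no stereocentre is formed.

Step 4
Reactants: 7 3,4,5-trimethoxybenzaldehyde bis[(trimethylsilyl)methyl] acetal
Product: 8 chloro(3,4,5-trimethoxyphenyl)methyl (trimethylsilyl)methyl ether (racemic; labile)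
Conditions: AcCl (1.05 equiv), ZnBr2 (0.1 mol %), CH2Cl2, 0 °C → rt; volatiles removed under high vacuum; used at once
Reagents that add atoms: acetyl chloride, CC(=O)Cl
Why: In this acetal–acyl chloride exchange (haloalkyl ether synthesis), acylation of one acetal oxygen expels (trimethylsilyl)methyl acetate and chloride captures the aryl-stabilised oxocarbenium ion under anhydrous conditions, which suits a chloride that would not survive the water of a direct aldehyde–alcohol–HCl condensation; the racemic centre is erased when the ylide forms.

Step 5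
Reactants: 8 chloro(3,4,5-trimethoxyphenyl)methyl (trimethylsilyl)methyl ether (2 equiv); 4 (5S)-5-[(1S,2R,5S)-menthyloxy]furan-2(5H)-one
Product: 10 (3S,3aR,6S,6aS)-3-[(1S,2R,5S)-menthyloxy]-6-(3,4,5-trimethoxyphenyl)tetrahydro-1H,3H-furo[3,4-c]furan-1-one (cis-fused; aryl on the convex face; menthyloxy anti to the oxolane ring), via carbonyl ylide 9 (not isolated)
Conditions: CsF (flame-dried, 4 equiv), MeCN, rt, slow addition of 8 to 4 and CsF
Reagents that add atoms: none
Why: Fluoride attack on silicon with loss of chloride (by way of the aryl-stabilised oxocarbenium ion) is a silicon-based 1,3-elimination that frees the non-stabilised carbonyl ylide 9, which adds to the butenolide C=C in a concerted suprafacial [π4s+π2s] 1,3-dipolar cycloaddition; the closest known reaction types are CsF-triggered carbonyl ylide additions of chloroalkyl silylmethyl ethers to acrylates, maleates and enones, and the additions of diazoalkanes, nitrile oxides and azomethine ylides to 5-alkoxybutenolides. The oxolane ring closes in one intermolecular three-atom-plus-two-atom union (C2–O1–C5 onto C3=C4) in which C2–C3 and C4–C5 form together, so it arrives cis-fused to the lactone as a 3,7-dioxabicyclo[3.3.0]octane. C3 and C4 are set by the alkene: its cis geometry is locked in the five-membered lactone and is transferred suprafacially (3,4-cis), and the bulky menthyloxy group on the 5S acetal carbon shields one face, so the dipole bonds to the opposite face and fixes the absolute sense (3aR,6aS). C2 is set by the outward (W-shaped) ylide geometry combined with an exo approach, in which the lactone ring points away from the ylide oxygen and the aryl group, leaving the aryl on the convex face and trans to the lactone carbonyl (6S). The step also needs regioselectivity: the electron-rich aryl group holds the positive end at C2, the largest HOMO coefficient sits on the unsubstituted CH2 terminus, and this end bonds to the β-carbon, which carries the largest LUMO coefficient of the enoate. Slow addition of 8 keeps the ylide concentration low, so that capture by the alkene should outrun dimerisation or collapse to the oxirane.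

Step 6
Reactants: 10 menthyl acetal cycloadduct
Product: 11 (3aR,6S,6aS)-3-hydroxy-6-(3,4,5-trimethoxyphenyl)tetrahydro-1H,3H-furo[3,4-c]furan-1-one (pseudoacid; lactol epimers)
Conditions: 2 M aq HCl–1,4-dioxane (1:3), 45 °C
Reagents that add atoms: water, O
Why: In this acid-catalysed hydrolysis of the acyloxy alkoxy acetal the lactone carboxyl group leaves, water adds to the menthyl oxocarbenium ion and menthol departs, after which the cis aldehyde acid recloses to the cis-fused pseudoacid, a sink that protects C4 from epimerisation, while the C2–O1 benzylic ether is deactivated towards ionisation by the carbonyl-bearing C3 and already holds the more stable 2,3-trans arrangement.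

Step 7
Reactants: 12 4-bromo-2-methoxyphenol
Product: 13 1-(benzyloxy)-4-bromo-2-methoxybenzene
Conditions: BnBr, K2CO3, acetone, reflux
Reagents that add atoms: benzyl bromide, BrCc1ccccc1
Why: Williamson ether synthesis on the phenoxide installs a benzyl group that masks the acidic phenol during the Grignard step and leaves in the hydrogenolysis that is needed anyway.

Step 8
Reactants: 13 1-(benzyloxy)-4-bromo-2-methoxybenzene (2.5 equiv); 11 pseudoacid
Product: 16 (3aR,6S,6aS)-3-[4-(benzyloxy)-3-methoxyphenyl]-6-(3,4,5-trimethoxyphenyl)tetrahydro-1H,3H-furo[3,4-c]furan-1-one (epimers at C3), via arylmagnesium bromide 14 (not isolated), via hydroxy acid 15 (not isolated)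
Conditions: Mg, THF, 40 °C; then 11 added to 14, THF, −40 → 0 °C; then 1 M aq HCl, rt
Reagents that add atoms: none
Why: This is Grignard addition to a pseudoacid, as in the preparation of 3-arylphthalides from 2-formylbenzoic acid: the first equivalent of 14 deprotonates the lactol and unmasks the aldehyde as its magnesium carboxylate, the second should add to the aldehyde faster than it enolises it at low temperature with 14 in excess, the carboxylate is inert, and acid work-up relactonises the cis hydroxy acid, whose new benzylic centre needs no control.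

Step 9
Reactants: 16 benzyl-protected aryl lactone
Product: 18 (2S,3S,4R)-4-(4-hydroxy-3-methoxybenzyl)-2-(3,4,5-trimethoxyphenyl)oxolane-3-carboxylic acid, via phenol lactone 17 (not isolated)
Conditions: H2 (1 atm), 10% Pd/C, EtOAc–EtOH, rt, stopped after uptake of two equivalents of H2
Reagents that add atoms: none
Why: In this catalytic hydrogenolysis the aryl benzyl ether should fall first, and the benzylic acyloxy C–O bond of the lactone (carboxylate leaving group, para-hydroxy activation) should then cleave faster than the hindered dialkyl-type benzylic ether C2–O1, turning C7' into CH2 without touching C2, C3 or C4.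

Step 10
Reactants: 18 oxolane-3-carboxylic acid
Product: 19 4-{[(3R,4R,5S)-4-(hydroxymethyl)-5-(3,4,5-trimethoxyphenyl)oxolan-3-yl]methyl}-2-methoxyphenol (target; 2S,3R,4R in the numbering used here)
Conditions: BH3·THF (4 equiv), THF, 0 °C → rt; then aq NH4Cl
Reagents that add atoms: none
Why: Borane reduces the carboxylic acid chemoselectively through the acyloxyborane under non-basic conditions, so the α-carbon C3 is not epimerised, the ethers and arenes are untouched, and the phenol only forms a borate that the work-up hydrolyses.

Compound list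
1 | furfural | O=Cc1ccco1 | starting material
2 | 5-hydroxyfuran-2(5H)-one (racemic) | OC1OC(=O)C=C1 | intermediate
3 | (+)-menthol, (1S,2R,5S) | C[C@H]1CC[C@@H]([C@H](C1)O)C(C)C | starting material
4 | (5S)-5-[(1S,2R,5S)-menthyloxy]furan-2(5H)-one | C[C@H]1CC[C@@H]([C@H](C1)O[C@@H]2C=CC(=O)O2)C(C)C | intermediate
5 | 3,4,5-trimethoxybenzaldehyde | COc1cc(C=O)cc(OC)c1OC | starting material
6 | (trimethylsilyl)methanol | C[Si](C)(C)CO | starting material
7 | 3,4,5-trimethoxybenzaldehyde bis[(trimethylsilyl)methyl] acetal | COc1cc(C(OC[Si](C)(C)C)OC[Si](C)(C)C)cc(OC)c1OC | intermediate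
8 | chloro(3,4,5-trimethoxyphenyl)methyl (trimethylsilyl)methyl ether (racemic) | COc1cc(C(Cl)OC[Si](C)(C)C)cc(OC)c1OC | intermediate
9 | 3,4,5-trimethoxybenzylidene(methylide)oxonium, the carbonyl ylide (not isolated) | COc1cc(C=[O+][CH2-])cc(OC)c1OC | intermediate
10 | (3S,3aR,6S,6aS)-3-[(1S,2R,5S)-menthyloxy]-6-(3,4,5-trimethoxyphenyl)tetrahydro-1H,3H-furo[3,4-c]furan-1-one | C[C@H]1CC[C@@H]([C@H](C1)O[C@@H]2[C@H]3CO[C@H](c4cc(OC)c(OC)c(OC)c4)[C@H]3C(=O)O2)C(C)C | intermediate
11 | (3aR,6S,6aS)-3-hydroxy-6-(3,4,5-trimethoxyphenyl)tetrahydro-1H,3H-furo[3,4-c]furan-1-one (lactol epimers) | OC1[C@H]2CO[C@H](c3cc(OC)c(OC)c(OC)c3)[C@H]2C(=O)O1 | intermediate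
12 | 4-bromo-2-methoxyphenol | COc1cc(Br)ccc1O | starting material
13 | 1-(benzyloxy)-4-bromo-2-methoxybenzene | COc1cc(Br)ccc1OCc1ccccc1 | intermediate
14 | 4-(benzyloxy)-3-methoxyphenylmagnesium bromide (not isolated) | COc1cc([Mg]Br)ccc1OCc1ccccc1 | intermediate
15 | (2S,3S,4R)-4-{[4-(benzyloxy)-3-methoxyphenyl](hydroxy)methyl}-2-(3,4,5-trimethoxyphenyl)oxolane-3-carboxylic acid (carbinol epimers; not isolated) | COc1cc(ccc1OCc1ccccc1)C(O)[C@H]2CO[C@H](c3cc(OC)c(OC)c(OC)c3)[C@H]2C(=O)O | intermediate
16 | (3aR,6S,6aS)-3-[4-(benzyloxy)-3-methoxyphenyl]-6-(3,4,5-trimethoxyphenyl)tetrahydro-1H,3H-furo[3,4-c]furan-1-one (epimers at C3) | COc1cc(ccc1OCc1ccccc1)C2[C@H]3CO[C@H](c4cc(OC)c(OC)c(OC)c4)[C@H]3C(=O)O2 | intermediate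
17 | (3aR,6S,6aS)-3-(4-hydroxy-3-methoxyphenyl)-6-(3,4,5-trimethoxyphenyl)tetrahydro-1H,3H-furo[3,4-c]furan-1-one (epimers at C3; not isolated) | COc1cc(ccc1O)C2[C@H]3CO[C@H](c4cc(OC)c(OC)c(OC)c4)[C@H]3C(=O)O2 | intermediate
18 | (2S,3S,4R)-4-(4-hydroxy-3-methoxybenzyl)-2-(3,4,5-trimethoxyphenyl)oxolane-3-carboxylic acid | COc1cc(C[C@H]2CO[C@H](c3cc(OC)c(OC)c(OC)c3)[C@H]2C(=O)O)ccc1O | intermediate
19 | 4-{[(3R,4R,5S)-4-(hydroxymethyl)-5-(3,4,5-trimethoxyphenyl)oxolan-3-yl]methyl}-2-methoxyphenol | COc1cc(C[C@H]2CO[C@H](c3cc(OC)c(OC)c(OC)c3)[C@H]2CO)ccc1O | target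

Total step count: 10. Longest linear sequence: 7 steps (1, 2, 5, 6, 8, 9, 10). The branch through steps 3 and 4 reaches step 5 in the same number of steps, and step 7 is a one-step side branch.

Steps most likely to fail

Step 5.
- **What may go wrong:** The short-lived ylide may be captured too slowly by a 1,2-disubstituted alkene. Exo/endo selectivity at C2 may erode, the dipole may add in part with reversed regiochemistry, and fluoride may epimerise the acetal carbon of 4 before cycloaddition.
- **Fallback (sets out from 4, returns at 10):** The two ring bonds are made one after the other by known reactions.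
  - Benzophenone-sensitised photoaddition of methanol (hν 350 nm, MeOH) delivers the hydroxymethyl radical to the β-carbon anti to the menthyloxy group. This gives the 4-(hydroxymethyl) lactone F1.
  - Neutral O-alkylation (3,4,5-trimethoxybenzyl bromide, Ag2O, CH2Cl2) gives the trimethoxybenzyl ether F2.
  - Acylation (LiN(SiMe3)2, CF3CO2CH2CF3, THF, −78 °C) gives the α-trifluoroacetyl lactone F3. Detrifluoroacetylative diazo transfer (MsN3, Et3N, MeCN) then gives the α-diazolactone F4.
  - Rh2(OAc)4 in CH2Cl2 closes the oxolane by 1,5 C–H insertion of the rhodium carbene into the benzylic ether C–H bond. The tether fixes the regiochemistry and the ring fusion can only be cis.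
  - If the aryl group is delivered to the concave face, the C6 epimer F5 is equilibrated to 10 with a trace of anhydrous acid, through reversible ionisation of the benzylic C–O bond.

Step 9.
- **What may go wrong:** The second benzylic C–O bond (C2–O1) may undergo hydrogenolysis at the same time, which opens the oxolane ring.
- **Fallback (sets out from 16, returns at 18):**
  - The hydrogenation (Pd/C, EtOAc) is stopped after one equivalent of H2. At that stage only the aryl benzyl ether should have been cleaved, and phenol lactone 17 is isolated.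
  - NaBH4 in aqueous NaOH–THF at 40–60 °C follows. The phenoxide expels the carboxylate by 1,6-elimination to the p-quinone methide acid F6, which takes up hydride at the exocyclic carbon C7'. This is the known borohydride deoxygenation of 4-hydroxybenzyl alcohols and esters.
  - Acidification gives 18. The trimethoxyphenyl ring has no free phenol, so C2–O1 cannot leave by this pathway.

Step 8.
- **What may go wrong:** The basic Grignard reagent may enolise the ring-opened aldehyde. This would epimerise C4 to the trans aldehyde, which cannot relactonise, or simply return starting material.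
- **Fallback (sets out from 11, returns at 16):**
  - Me3SiCHN2 in toluene–MeOH traps the open tautomer as the methyl ester aldehyde F7.
  - A rhodium-catalysed 1,2-addition of commercial 4-(benzyloxy)-3-methoxyphenylboronic acid (Rh(acac)(coe)2, P(t-Bu)3, DME–H2O, rt) proceeds under nearly neutral conditions. It is known for aldehydes and for 2-formylbenzoates on the way to phthalides, and it gives the hydroxy ester F8.
  - F8 lactonises with catalytic TsOH to 16.

Further compounds
F1 | step 5 | (4R,5S)-4-(hydroxymethyl)-5-[(1S,2R,5S)-menthyloxy]dihydrofuran-2(3H)-one | C[C@H]1CC[C@@H]([C@H](C1)O[C@@H]2[C@@H](CO)CC(=O)O2)C(C)C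
F2 | step 5 | (4R,5S)-5-[(1S,2R,5S)-menthyloxy]-4-{[(3,4,5-trimethoxybenzyl)oxy]methyl}dihydrofuran-2(3H)-one | C[C@H]1CC[C@@H]([C@H](C1)O[C@@H]2[C@@H](COCc3cc(OC)c(OC)c(OC)c3)CC(=O)O2)C(C)C
F3 | step 5 | 3-(trifluoroacetyl) derivative of F2 (C3 not defined) | C[C@H]1CC[C@@H]([C@H](C1)O[C@@H]2[C@@H](COCc3cc(OC)c(OC)c(OC)c3)C(C(=O)C(F)(F)F)C(=O)O2)C(C)C
F4 | step 5 | (4R,5S)-3-diazo-5-[(1S,2R,5S)-menthyloxy]-4-{[(3,4,5-trimethoxybenzyl)oxy]methyl}dihydrofuran-2(3H)-one | C[C@H]1CC[C@@H]([C@H](C1)O[C@@H]2[C@@H](COCc3cc(OC)c(OC)c(OC)c3)C(=[N+]=[N-])C(=O)O2)C(C)C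
F5 | step 5 | (3S,3aR,6R,6aS)-3-[(1S,2R,5S)-menthyloxy]-6-(3,4,5-trimethoxyphenyl)tetrahydro-1H,3H-furo[3,4-c]furan-1-one (C6 epimer of 10) | C[C@H]1CC[C@@H]([C@H](C1)O[C@@H]2[C@H]3CO[C@@H](c4cc(OC)c(OC)c(OC)c4)[C@H]3C(=O)O2)C(C)C
F6 | step 9 | (2S,3S,4R)-4-[(3-methoxy-4-oxocyclohexa-2,5-dien-1-ylidene)methyl]-2-(3,4,5-trimethoxyphenyl)oxolane-3-carboxylic acid | COC1=CC(=C[C@H]2CO[C@H](c3cc(OC)c(OC)c(OC)c3)[C@H]2C(=O)O)C=CC1=O
F7 | step 8 | methyl (2S,3S,4R)-4-formyl-2-(3,4,5-trimethoxyphenyl)oxolane-3-carboxylate | O=C[C@H]1CO[C@H](c2cc(OC)c(OC)c(OC)c2)[C@H]1C(=O)OC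
F8 | step 8 | methyl (2S,3S,4R)-4-{[4-(benzyloxy)-3-methoxyphenyl](hydroxy)methyl}-2-(3,4,5-trimethoxyphenyl)oxolane-3-carboxylate (carbinol epimers) | COc1cc(ccc1OCc1ccccc1)C(O)[C@H]2CO[C@H](c3cc(OC)c(OC)c(OC)c3)[C@H]2C(=O)OC
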